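Ring carbons are numbered as in germacrane: C1–C10 in the ring, methyl C14 on C10, C15 on C4, and C11 on C7 carrying methyl C13 and C12. Compound numbers are those of the steps and of the list after them.

Assumption: C9 is carried as a racemic carbinol (a pair of C9 epimers once the oxiranes are in place); its configuration is erased in the last step.

Remark on descriptors: the formal descriptor at C7 depends on the C9 substituent, which changes the ranking of C6 and C8. The spatial arrangement that is 7S in 24 and 28 is 7R in 25, 26 and 27.

## Analysis of the target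

Compound 28 is a ten-membered carbocycle with an E enone, C9(=O)–C10(C14)=C1, an oxirane across C4–C5 with the acetoxymethyl C15 on C4, and a spiro oxirane across C7–C11 with C13 and the acetoxymethyl C12 on C11. All four stereocentres (4R, 5R, 7S, 11R) are oxirane carbons, and three of them are fully substituted. Within each oxirane the relative configuration is that of a syn addition to an alkene. C3 and C6 are cis on the C4–C5 oxirane, so the parent C4=C5 alkene has C15 trans to C6; C12 is cis to C8 on the C7–C11 oxirane, so the parent C7=C11 alkene has C12 cis to C8. The two oxiranes are separated by C6 and are related only through absolute control. The sensitive groups are the β,γ-epoxy ketone O=C9–C8H2–C7(O), which opens on enolisation toward C8, the two 2,3-epoxy acetates, the enone, and the medium ring, which invites transannular reactions. The hard part is the C7=C11 alkene: it is tetrasubstituted, its four substituents (C6, C8, C12, C13) are all unbiased sp3 carbons, and no intermolecular olefination tells them apart. The strategy rests on the C9 oxygen lying two atoms from C7: an ester between O9 and the C12 carboxyl closes the six-membered ring O9–C12–C11=C7–C8–C9, and an endocyclic alkene in that ring can only have C12 cis to C8.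

## Retrosynthetic reasoning

28 ⇒ 27 ⇒ 26. The C9 carbonyl is taken back to the carbinol and then to its benzyl-type ether. No C–C bond is cut. The gain is that the base-labile β,γ-epoxy ketone exists only in the last flask. The forward steps must be a neutral oxidative ether cleavage and a buffered oxidation.

26 ⇒ 25 ⇒ 23. The four C–O bonds of the two oxiranes are removed together, leading through diol 25 to the bis-allylic diol 23. The cut is made here because each primary hydroxyl (on C15 and on C12) sits on the alkene it has to direct, and because the oxiranes would not survive the acid and base steps that build the ring. The forward reaction has to set four stereocentres by reagent control. Both alkenes call for the same enantiomer of the chiral ligand, so one operation serves, with 24 on the way.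

23 ⇒ 22 ⇒ 21. The C15 carbinol is traced to the ester of 21 and the C12 hydroxyl to its silyl ether. These are functional group changes only, and they expose the ring-closing disconnection.

21 ⇒ 20 ⇒ 19. The ring is opened at C4=C5. This is the one ring bond whose formation by carbonyl olefination gives what the target needs: the conjugated ester forms with C15 trans to C6, which is also the less strained ring-cis arrangement, and C15 arrives one reduction away from the carbinol. Cutting C1=C10 would mean closing a ring-trans trisubstituted alkene, and C7=C11 cannot be closed with geometric control. The forward step must outrun oligomerisation and must not enolise the aldehyde of 20.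

19 ⇒ 16 + 17. The C3–C4 bond is cut between a primary iodide and carbanion 18 derived from 17. This is a plain SN2 bond formation that attaches C4 and C15 with the phosphorus handle already in place.

16 ⇒ 15 ⇒ 14 ⇒ 13 ⇒ 12. No skeletal bond is cut. The iodide goes back to the silyl ether that came in with 5, and the C9 and C12 oxygens are differentiated: a benzyl-type ether on C9 that lasts to the end, and a bulky silyl ether on C12 that is released just before the epoxidation.

12 ⇒ 11. The two carbinols are rejoined as the lactone (C12–O9 bond). In the forward sense hydride cuts the tether; C12 returns as the hydroxymethyl group that will direct the epoxidation and O9 as the carbinol of the future ketone, so no atom of the tether is wasted.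

11 ⇒ 10. This is the key disconnection. C7=C11 is cut to a C7 ketone and a C11 phosphonate carbanion that hangs on O9 through the C12 ester. The cut turns the geometry problem into a ring-size fact. The forward reaction must deprotonate the phosphonate and not the ketone, whose enolate could expel the C9 acyloxy group.

10 ⇒ 8 + 9. The ester C–O bond is cut, which separates C11–C13 (acid 9) from the aldol adduct 8.

8 ⇒ 6 + 5 (through enolate 7). The C8–C9 bond is cut as an aldol. C5–C8 come from one commercial ketone that already carries the masked C5 aldehyde. The forward reaction needs enolisation on the methyl side and 1,2-addition to the enal.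

5 ⇒ 3 + 4, and 3 ⇒ 2 ⇒ 1. The C1=C10 bond is cut as a Wittig reaction of a stabilised ylide, which sets the E geometry needed in the ring. C1–C3 come from the diol 1.

## Alternatives that were turned down

Alternative 1: The ring would be cut at C9–C10 and closed last.
- Forward step: the open-chain precursor A2 already carries both oxiranes, both acetates, a C9 aldehyde and a C10 alkenyl iodide. CrCl2 with a catalytic amount of NiCl2 turns the iodide into an alkenyl species of trivalent chromium, which adds to the aldehyde and gives the ten-membered allylic alcohol A1 as a pair of C9 epimers. A1 is the same compound as 27, one oxidation short of 28.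
- For: this closure is among the most dependable for strained medium rings, keeps the alkenyl geometry, and tolerates esters and oxiranes. All four stereocentres would be set on an open chain, where hydroxyl-directed asymmetric epoxidation meets no conformational bias from a ring. On that point it is stronger than the chosen route, whose epoxidation has to work on a ten-membered ring.
- Against: A2 is a β,γ-epoxy aldehyde (C9 aldehyde, C8 methylene, C7 oxirane) that opens to a γ-hydroxy enal on the slightest enolisation. It has to be made, kept and cyclised at high dilution next to Lewis-acidic chromium salts. The whole stereochemical investment is staked on the last C–C bond. The plan also says nothing about how the C7=C11 geometry behind the oxirane is obtained, which is the real problem of the target.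
- Comparison: the chosen strategy answers the geometry question in step 6 on a cheap fragment and spends its risk early. In step count there is little to choose.

Alternative 2: C6–C7 and C11–C12 would be cut across an alkyne.
- Forward step: the magnesium alkoxide of but-2-yn-1-ol A4 takes up the acetal Grignard reagent A5 under CuI catalysis in an anti carbomagnesiation (new bond C6–C7, magnesium on C11 in a five-membered chelate). CO2 then carboxylates C11, and acid closes butenolide A3.
- For: one operation from three cheap components gives a tetrasubstituted alkene locked in a five-membered lactone. In step economy for the core this beats the chosen route, which needs six steps to reach 11.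
- Against: the lactone oxygen of A3 sits on C8, a plain methylene in 28. After the lactone is opened, that oxygen has to be exchanged for the C8–C9 bond, and the two primary allylic hydroxyls then flanking the alkene (on C8 and C12) are almost indistinguishable. A5 is a β-alkoxy organomagnesium with a fragmentation pathway of its own, and a sluggish partner for a carbometalation that works best with allyl-, aryl- or vinylmagnesium reagents. C1–C4, C9 and C10 are all still to be added.
- Comparison: the chosen tether uses the C9 oxygen, which is the carbonyl oxygen of the target, so nothing has to be excised, and lactone 11 already holds C1–C3 and C5–C13.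

Alternative 3: The ring would be cut at C2–C3.
- Forward step: in the open-chain precursor A7, C2 carries a phenylsulfonyl group and is allylic to C1=C10, and C3 is an allylic chloride on C4=C5. KN(SiMe3)2 deprotonates C2, and the carbanion displaces chloride to give the ten-membered triene A6.
- For: intramolecular alkylation of a sulfone-stabilised allylic carbanion is the best-precedented way to close germacrane rings. It is irreversible, involves no enolisable aldehyde, and all three alkenes are in place before closure. As a ring closure it is a stronger bet than step 14 of the chosen route.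
- Against: the sulfone has to be introduced and then removed reductively next to an allylic position, where double-bond migration or loss of the C1=C10 geometry threatens. An ambident allylic carbanion (α versus γ) meets an ambident allylic chloride (SN2 versus SN2′). The C4=C5 unit with C3 cis to C6 needs a separate stereoselective olefination. The three hydroxyls carry the same silyl group and still have to be told apart. As in alternative 1, there is no device for the C7=C11 geometry.
- Comparison: the chosen route supplies that device. Its ring closure also builds C4=C5 in the same operation, with the geometry favoured both by the olefination and by ring strain, and delivers C15 with no auxiliary group to remove.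

Key step: step 6

## Route

Step 1
Reactants: 1 propane-1,3-diol
Product: 2 3-[(tert-butyldimethylsilyl)oxy]propan-1-ol
Conditions: NaH (1.0 equiv), THF, 0 °C to rt; then TBSCl (1.0 equiv), rt
Reagents that add atoms: tert-butyldimethylsilyl chloride, CC(C)(C)[Si](C)(C)Cl
Why: O-Silylation of the sparingly soluble monosodium alkoxide, which biases the reaction toward the mono-ether of the symmetric diol.

Step 2
Reactants: 2 3-[(tert-butyldimethylsilyl)oxy]propan-1-ol
Product: 3 3-[(tert-butyldimethylsilyl)oxy]propanal
Conditions: TEMPO (10 mol%), PhI(OAc)2 (1.1 equiv), CH2Cl2, rt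
Reagents that add atoms: none
Why: Oxoammonium-mediated alcohol oxidation stops at the aldehyde and is non-basic, so the β-silyloxy aldehyde should not eliminate.

Step 3
Reactants: 3 3-[(tert-butyldimethylsilyl)oxy]propanal; 4 2-(triphenylphosphoranylidene)propanal
Product: 5 (E)-5-[(tert-butyldimethylsilyl)oxy]-2-methylpent-2-enal
Conditions: toluene, 80 °C
Reagents that add atoms: none
Why: Wittig olefination with a formyl-stabilised ylide, whose reversible addition leads to the E trisubstituted enal (CHO trans to the chain); this fixes the later C1=C10 geometry with C2 trans to C9. The conjugated product is less electrophilic than 3, so a second homologation should be minor.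

Step 4
Reactants: 6 4,4-dimethoxybutan-2-one; 5 (E)-5-[(tert-butyldimethylsilyl)oxy]-2-methylpent-2-enal
Product: 8 (E)-9-[(tert-butyldimethylsilyl)oxy]-5-hydroxy-1,1-dimethoxy-6-methylnon-6-en-3-one (racemic), via lithium enolate 7 (not isolated)
Conditions: LiN(iPr)2 (1.05 equiv), THF, −78 °C, 6 added dropwise; then 5, −78 °C; AcOH in THF at −78 °C
Reagents that add atoms: none
Why: Directed aldol addition: kinetic deprotonation at the methyl group gives enolate 7, which adds 1,2 to the enal and forms C8–C9. The cold acidic quench is meant to prevent retro-aldol cleavage and dehydration; the new C9 carbinol is racemic, which does not matter because C9 ends as a ketone.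

Step 5
Reactants: 8 (E)-9-[(tert-butyldimethylsilyl)oxy]-5-hydroxy-1,1-dimethoxy-6-methylnon-6-en-3-one; 9 2-(diethoxyphosphoryl)propanoic acid
Product: 10 (3E)-1-[(tert-butyldimethylsilyl)oxy]-9,9-dimethoxy-4-methyl-7-oxonon-3-en-5-yl 2-(diethoxyphosphoryl)propanoate (mixture of diastereomers at C9 and C11)
Conditions: DCC (1.2 equiv), DMAP (10 mol%), CH2Cl2, 0 °C
Reagents that add atoms: none
Why: Steglich esterification under cold, nearly neutral conditions, chosen so that the acylated aldol does not lose the acyloxy group by β-elimination. The diastereomer mixture is of no consequence because C11 becomes sp2 in the next step.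

Step 6
Reactants: 10 (3E)-1-[(tert-butyldimethylsilyl)oxy]-9,9-dimethoxy-4-methyl-7-oxonon-3-en-5-yl 2-(diethoxyphosphoryl)propanoate
Product: 11 6-{(2E)-5-[(tert-butyldimethylsilyl)oxy]pent-2-en-2-yl}-4-(2,2-dimethoxyethyl)-3-methyl-5,6-dihydro-2H-pyran-2-one (racemic at C9)
Conditions: LiCl (5 equiv), DBU (1.2 equiv), MeCN (0.02 M), 0 °C to rt
Reagents that add atoms: none
Why: Lithium ion chelates the phosphoryl and ester carbonyl oxygens and makes the C11–H acidic enough for the amidine base, so the phosphonate is deprotonated in preference to the ketone. The carbanion adds to the C7 ketone; the alkoxide closes to an oxaphosphetane, which collapses with loss of diethyl phosphate to give C7=C11. The closest known reaction type is the intramolecular Horner–Wadsworth–Emmons reaction (Masamune–Roush conditions) of β-(phosphonoacyloxy) ketones to α,β-unsaturated δ-lactones. The six-membered ring (C11, C12, O, C9, C8, C7) closes in a 6-(enolendo)-exo-trig mode. No stereocentre is created: C9 is untouched and the C11 centre of 10 disappears. The stereochemical result is the alkene geometry, which is dictated by the ring, because an endocyclic double bond in a six-membered lactone must hold C12 cis to C8. The selectivity needed is chemoselective deprotonation: an enolate toward C8 could expel the C9 carboxylate, and one toward C6 could expel methoxide. This is secured by the acidity gap under lithium chelation, the mild base and the fast six-membered closure. The C1=C10 geometry, the acetal and the silyl ether are not involved.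

Step 7
Reactants: 11 6-{(2E)-5-[(tert-butyldimethylsilyl)oxy]pent-2-en-2-yl}-4-(2,2-dimethoxyethyl)-3-methyl-5,6-dihydro-2H-pyran-2-one
Product: 12 (2E,6E)-9-[(tert-butyldimethylsilyl)oxy]-3-(2,2-dimethoxyethyl)-2,6-dimethylnona-2,6-diene-1,5-diol (racemic; C12 hydroxymethyl cis to the C8 methylene)
Conditions: i-Bu2AlH (4 equiv), CH2Cl2, −78 to 0 °C; aq. potassium sodium tartrate work-up
Reagents that add atoms: none
Why: 1,2-Reduction of the unsaturated lactone by an electrophilic aluminium hydride, through the lactol to the diol, with no conjugate reduction expected for a tetrasubstituted enoate. The alkene geometry set in step 6 is kept, and the acetal should survive at or below 0 °C.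

Step 8
Reactants: 12 (2E,6E)-9-[(tert-butyldimethylsilyl)oxy]-3-(2,2-dimethoxyethyl)-2,6-dimethylnona-2,6-diene-1,5-diol
Product: 13 (2E,6E)-9-[(tert-butyldimethylsilyl)oxy]-1-[(tert-butyldiphenylsilyl)oxy]-3-(2,2-dimethoxyethyl)-2,6-dimethylnona-2,6-dien-5-ol
Conditions: TBDPSCl (1.05 equiv), imidazole, CH2Cl2, 0 °C
Reagents that add atoms: tert-butyldiphenylsilyl chloride, CC(C)(C)[Si](Cl)(c1ccccc1)c1ccccc1
Why: Sterically controlled O-silylation: the bulky chlorosilane should take the primary C12 hydroxyl and leave the hindered secondary C9 hydroxyl.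

Step 9
Reactants: 13 (2E,6E)-9-[(tert-butyldimethylsilyl)oxy]-1-[(tert-butyldiphenylsilyl)oxy]-3-(2,2-dimethoxyethyl)-2,6-dimethylnona-2,6-dien-5-ol
Product: 14 (2E,6E)-9-[(tert-butyldimethylsilyl)oxy]-1-[(tert-butyldiphenylsilyl)oxy]-3-(2,2-dimethoxyethyl)-5-[(4-methoxybenzyl)oxy]-2,6-dimethylnona-2,6-diene
Conditions: NaH, 4-methoxybenzyl chloride, Bu4NI (10 mol%), DMF, 0 °C to rt
Reagents that add atoms: 4-methoxybenzyl chloride, COc1ccc(CCl)cc1
Why: Williamson etherification of the C9 alkoxide. This ether is chosen because it can be removed at the very end by neutral oxidation in the presence of oxiranes and acetates.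

Step 10
Reactants: 14 (2E,6E)-9-[(tert-butyldimethylsilyl)oxy]-1-[(tert-butyldiphenylsilyl)oxy]-3-(2,2-dimethoxyethyl)-5-[(4-methoxybenzyl)oxy]-2,6-dimethylnona-2,6-diene
Product: 15 (3E,7E)-9-[(tert-butyldiphenylsilyl)oxy]-7-(2,2-dimethoxyethyl)-5-[(4-methoxybenzyl)oxy]-4,8-dimethylnona-3,7-dien-1-ol
Conditions: camphorsulfonic acid (10 mol%), MeOH/CH2Cl2 1:1, 0 °C
Reagents that add atoms: none
Why: Acid-catalysed methanolysis of silyl ethers, which cleaves the primary tert-butyldimethylsilyl ether much faster than the bulkier tert-butyldiphenylsilyl ether. In methanol the dimethyl acetal only exchanges with the solvent.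

Step 11
Reactants: 15 (3E,7E)-9-[(tert-butyldiphenylsilyl)oxy]-7-(2,2-dimethoxyethyl)-5-[(4-methoxybenzyl)oxy]-4,8-dimethylnona-3,7-dien-1-ol
Product: 16 (3E,7E)-9-[(tert-butyldiphenylsilyl)oxy]-7-(2,2-dimethoxyethyl)-1-iodo-5-[(4-methoxybenzyl)oxy]-4,8-dimethylnona-3,7-diene
Conditions: I2, PPh3, imidazole, CH2Cl2, 0 °C to rt
Reagents that add atoms: iodine, II
Why: Appel-type iodination: the alkoxyphosphonium ion is displaced by iodide at the primary carbon. Imidazole keeps the medium buffered for the acetal and the ethers.

Step 12
Reactants: 16 (3E,7E)-9-[(tert-butyldiphenylsilyl)oxy]-7-(2,2-dimethoxyethyl)-1-iodo-5-[(4-methoxybenzyl)oxy]-4,8-dimethylnona-3,7-diene; 17 triethyl phosphonoacetate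
Product: 19 ethyl (5E,9E)-11-[(tert-butyldiphenylsilyl)oxy]-2-(diethoxyphosphoryl)-9-(2,2-dimethoxyethyl)-7-[(4-methoxybenzyl)oxy]-6,10-dimethylundeca-5,9-dienoate, via sodium phosphonoacetate carbanion 18 (not isolated)
Conditions: NaH, 17 (3 equiv), DMF, 0 °C to rt; then 16, 50 °C
Reagents that add atoms: none
Why: SN2 C-alkylation of a soft, weakly basic phosphonate carbanion forms C3–C4. The excess of carbanion limits dialkylation and its low basicity limits elimination of the homoallylic iodide; the new C4 centre is unimportant because it becomes sp2 in step 14.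

Step 13
Reactants: 19 ethyl (5E,9E)-11-[(tert-butyldiphenylsilyl)oxy]-2-(diethoxyphosphoryl)-9-(2,2-dimethoxyethyl)-7-[(4-methoxybenzyl)oxy]-6,10-dimethylundeca-5,9-dienoate
Product: 20 ethyl (5E,9E)-11-[(tert-butyldiphenylsilyl)oxy]-2-(diethoxyphosphoryl)-7-[(4-methoxybenzyl)oxy]-6,10-dimethyl-9-(2-oxoethyl)undeca-5,9-dienoate
Conditions: 10% aq. oxalic acid on SiO2, CH2Cl2, rt; product used at once
Reagents that add atoms: water, O
Why: Mild heterogeneous acetal hydrolysis, chosen so that the silyl and benzyl-type ethers survive and the new β,γ-unsaturated aldehyde is not enolised.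

Step 14
Reactants: 20 ethyl (5E,9E)-11-[(tert-butyldiphenylsilyl)oxy]-2-(diethoxyphosphoryl)-7-[(4-methoxybenzyl)oxy]-6,10-dimethyl-9-(2-oxoethyl)undeca-5,9-dienoate
Product: 21 ethyl (1(10)E,4E,7(11)Z)-12-[(tert-butyldiphenylsilyl)oxy]-9-[(4-methoxybenzyl)oxy]germacra-1(10),4,7(11)-trien-15-oate (racemic at C9; ring bonds cis at C4=C5, ester trans to C6, C12 cis to C8)
Conditions: LiCl (10 equiv), DBU (3 equiv), MeCN, rt, slow addition of 20 to a final concentration of about 1 mM
Reagents that add atoms: none
Why: Ring-closing Horner–Wadsworth–Emmons olefination (Masamune–Roush conditions) forms C4=C5 and the ten-membered ring. The usual preference for the ester trans to the β-substituent and the lower strain of a ring-cis alkene both point to the isomer needed, and high dilution is used against oligomers.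

Step 15
Reactants: 21 ethyl (1(10)E,4E,7(11)Z)-12-[(tert-butyldiphenylsilyl)oxy]-9-[(4-methoxybenzyl)oxy]germacra-1(10),4,7(11)-trien-15-oate
Product: 22 (1(10)E,4E,7(11)Z)-12-[(tert-butyldiphenylsilyl)oxy]-9-[(4-methoxybenzyl)oxy]germacra-1(10),4,7(11)-trien-15-ol
Conditions: i-Bu2AlH (3 equiv), CH2Cl2, −78 °C; aq. potassium sodium tartrate work-up
Reagents that add atoms: none
Why: 1,2-Reduction of the conjugated ester to the primary allylic alcohol at C15; the ethers and alkenes are inert.

Step 16
Reactants: 22 (1(10)E,4E,7(11)Z)-12-[(tert-butyldiphenylsilyl)oxy]-9-[(4-methoxybenzyl)oxy]germacra-1(10),4,7(11)-trien-15-ol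
Product: 23 (1(10)E,4E,7(11)Z)-9-[(4-methoxybenzyl)oxy]germacra-1(10),4,7(11)-triene-12,15-diol
Conditions: Bu4NF, THF, 0 °C to rt
Reagents that add atoms: none
Why: Fluoride-induced cleavage of the silyl ether frees the C12 hydroxyl; the C9 ether stays in place.

Step 17
Reactants: 23 (1(10)E,4E,7(11)Z)-9-[(4-methoxybenzyl)oxy]germacra-1(10),4,7(11)-triene-12,15-diol
Product: 25 (4R,5R,7R,11R)-4,5:7,11-diepoxy-9-[(4-methoxybenzyl)oxy]germacr-1(10)-ene-12,15-diol (both C9 epimers), via 7,11-monoepoxide 24 (not isolated)
Conditions: Ti(OiPr)4 (2.4 equiv), D-(−)-diethyl tartrate (2.9 equiv), t-BuOOH (6 equiv, anhydrous), 4 Å MS, CH2Cl2, −25 °C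
Reagents that add atoms: tert-butyl hydroperoxide, CC(C)(C)OO
Why: Sharpless asymmetric epoxidation: each primary allylic hydroxyl binds titanium and delivers oxygen to its own alkene, while the ether-protected C1=C10 is inert. L-(+)-tartrate gives the S configuration at the hydroxymethyl-bearing oxirane carbon (as in (2S,3S)-epoxygeraniol); C4 and C11 are the counterparts of that carbon and must be R, hence the D-(−) ligand for both alkenes. Syn addition across C4=C5 (C15 trans to C6) and C7=C11 (C12 cis to C8) then fixes C5 and C7; the more electron-rich tetrasubstituted alkene is expected to react first (24), but either order leads to 25.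

Step 18
Reactants: 25 (4R,5R,7R,11R)-4,5:7,11-diepoxy-9-[(4-methoxybenzyl)oxy]germacr-1(10)-ene-12,15-diol
Product: 26 (4R,5R,7R,11R)-4,5:7,11-diepoxy-9-[(4-methoxybenzyl)oxy]germacr-1(10)-ene-12,15-diyl diacetate
Conditions: Ac2O, pyridine, DMAP (5 mol%), CH2Cl2, 0 °C
Reagents that add atoms: acetic anhydride, CC(=O)OC(C)=O
Why: Nucleophile-catalysed O-acylation of the two primary epoxy alcohols under conditions that leave oxiranes untouched.

Step 19
Reactants: 26 (4R,5R,7R,11R)-4,5:7,11-diepoxy-9-[(4-methoxybenzyl)oxy]germacr-1(10)-ene-12,15-diyl diacetate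
Product: 27 (4R,5R,7R,11R)-4,5:7,11-diepoxy-9-hydroxygermacr-1(10)-ene-12,15-diyl diacetate (both C9 epimers)
Conditions: DDQ (1.3 equiv), CH2Cl2/aq. NaH2PO4–Na2HPO4 buffer (pH 7), 0 °C
Reagents that add atoms: none
Why: Oxidative cleavage of the 4-methoxybenzyl ether by hydride abstraction and hydrolysis of the oxocarbenium ion. The medium is neutral, so acetates and oxiranes should persist.

Step 20
Reactants: 27 (4R,5R,7R,11R)-4,5:7,11-diepoxy-9-hydroxygermacr-1(10)-ene-12,15-diyl diacetate
Product: 28 (1(10)E,4R,5R,7S,11R)-4,5:7,11-diepoxy-9-oxogermacr-1(10)-ene-12,15-diyl diacetate (CNP0185847.3)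
Conditions: Dess–Martin periodinane (1.5 equiv), pyridine (3 equiv), CH2Cl2, 0 °C to rt
Reagents that add atoms: none
Why: Dess–Martin oxidation of the allylic carbinol to the enone under buffered, non-basic conditions, so the β,γ-epoxy ketone is not opened. Both C9 epimers converge on the single target.

## Compound list

1 | propane-1,3-diol | OCCCO | starting material
2 | 3-[(tert-butyldimethylsilyl)oxy]propan-1-ol | OCCCO[Si](C)(C)C(C)(C)C | intermediate
3 | 3-[(tert-butyldimethylsilyl)oxy]propanal | O=CCCO[Si](C)(C)C(C)(C)C | intermediate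
4 | 2-(triphenylphosphoranylidene)propanal | CC(C=O)=P(c1ccccc1)(c1ccccc1)c1ccccc1 | starting material
5 | (E)-5-[(tert-butyldimethylsilyl)oxy]-2-methylpent-2-enal | O=C/C(C)=C/CCO[Si](C)(C)C(C)(C)C | intermediate
6 | 4,4-dimethoxybutan-2-one | COC(CC(C)=O)OC | starting material
7 | lithium 4,4-dimethoxybut-1-en-2-olate (not isolated) | [Li+].[O-]C(=C)CC(OC)OC | intermediate
8 | (E)-9-[(tert-butyldimethylsilyl)oxy]-5-hydroxy-1,1-dimethoxy-6-methylnon-6-en-3-one (racemic) | COC(OC)CC(=O)CC(O)/C(C)=C/CCO[Si](C)(C)C(C)(C)C | intermediate
9 | 2-(diethoxyphosphoryl)propanoic acid | CCOP(=O)(OCC)C(C)C(O)=O | starting material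
10 | (3E)-1-[(tert-butyldimethylsilyl)oxy]-9,9-dimethoxy-4-methyl-7-oxonon-3-en-5-yl 2-(diethoxyphosphoryl)propanoate (diastereomer mixture) | CCOP(=O)(OCC)C(C)C(=O)OC(CC(=O)CC(OC)OC)/C(C)=C/CCO[Si](C)(C)C(C)(C)C | intermediate
11 | 6-{(2E)-5-[(tert-butyldimethylsilyl)oxy]pent-2-en-2-yl}-4-(2,2-dimethoxyethyl)-3-methyl-5,6-dihydro-2H-pyran-2-one (racemic) | CC1=C(CC(OC)OC)CC(/C(C)=C/CCO[Si](C)(C)C(C)(C)C)OC1=O | intermediate
12 | (2E,6E)-9-[(tert-butyldimethylsilyl)oxy]-3-(2,2-dimethoxyethyl)-2,6-dimethylnona-2,6-diene-1,5-diol (racemic; C12 cis to C8) | OC/C(C)=C(/CC(OC)OC)CC(O)/C(C)=C/CCO[Si](C)(C)C(C)(C)C | intermediate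
13 | (2E,6E)-9-[(tert-butyldimethylsilyl)oxy]-1-[(tert-butyldiphenylsilyl)oxy]-3-(2,2-dimethoxyethyl)-2,6-dimethylnona-2,6-dien-5-ol | CC(C)(C)[Si](c1ccccc1)(c1ccccc1)OC/C(C)=C(/CC(OC)OC)CC(O)/C(C)=C/CCO[Si](C)(C)C(C)(C)C | intermediate
14 | (2E,6E)-9-[(tert-butyldimethylsilyl)oxy]-1-[(tert-butyldiphenylsilyl)oxy]-3-(2,2-dimethoxyethyl)-5-[(4-methoxybenzyl)oxy]-2,6-dimethylnona-2,6-diene | CC(C)(C)[Si](c1ccccc1)(c1ccccc1)OC/C(C)=C(/CC(OC)OC)CC(OCc1ccc(OC)cc1)/C(C)=C/CCO[Si](C)(C)C(C)(C)C | intermediate
15 | (3E,7E)-9-[(tert-butyldiphenylsilyl)oxy]-7-(2,2-dimethoxyethyl)-5-[(4-methoxybenzyl)oxy]-4,8-dimethylnona-3,7-dien-1-ol | CC(C)(C)[Si](c1ccccc1)(c1ccccc1)OC/C(C)=C(/CC(OC)OC)CC(OCc1ccc(OC)cc1)/C(C)=C/CCO | intermediate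
16 | (3E,7E)-9-[(tert-butyldiphenylsilyl)oxy]-7-(2,2-dimethoxyethyl)-1-iodo-5-[(4-methoxybenzyl)oxy]-4,8-dimethylnona-3,7-diene | CC(C)(C)[Si](c1ccccc1)(c1ccccc1)OC/C(C)=C(/CC(OC)OC)CC(OCc1ccc(OC)cc1)/C(C)=C/CCI | intermediate
17 | triethyl phosphonoacetate | CCOC(=O)CP(=O)(OCC)OCC | starting material
18 | sodium salt of triethyl phosphonoacetate (not isolated) | [Na+].CCOC(=O)[CH-]P(=O)(OCC)OCC | intermediate
19 | ethyl (5E,9E)-11-[(tert-butyldiphenylsilyl)oxy]-2-(diethoxyphosphoryl)-9-(2,2-dimethoxyethyl)-7-[(4-methoxybenzyl)oxy]-6,10-dimethylundeca-5,9-dienoate | CC(C)(C)[Si](c1ccccc1)(c1ccccc1)OC/C(C)=C(/CC(OC)OC)CC(OCc1ccc(OC)cc1)/C(C)=C/CCC(C(=O)OCC)P(=O)(OCC)OCC | intermediate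
20 | ethyl (5E,9E)-11-[(tert-butyldiphenylsilyl)oxy]-2-(diethoxyphosphoryl)-7-[(4-methoxybenzyl)oxy]-6,10-dimethyl-9-(2-oxoethyl)undeca-5,9-dienoate | CC(C)(C)[Si](c1ccccc1)(c1ccccc1)OC/C(C)=C(/CC=O)CC(OCc1ccc(OC)cc1)/C(C)=C/CCC(C(=O)OCC)P(=O)(OCC)OCC | intermediate
21 | ethyl (1(10)E,4E,7(11)Z)-12-[(tert-butyldiphenylsilyl)oxy]-9-[(4-methoxybenzyl)oxy]germacra-1(10),4,7(11)-trien-15-oate (racemic at C9) | CCOC(=O)/C1=C/C/C(=C(\C)CO[Si](c2ccccc2)(c2ccccc2)C(C)(C)C)CC(OCc2ccc(OC)cc2)/C(C)=C/CC1 | intermediate
22 | (1(10)E,4E,7(11)Z)-12-[(tert-butyldiphenylsilyl)oxy]-9-[(4-methoxybenzyl)oxy]germacra-1(10),4,7(11)-trien-15-ol | OC/C1=C/C/C(=C(\C)CO[Si](c2ccccc2)(c2ccccc2)C(C)(C)C)CC(OCc2ccc(OC)cc2)/C(C)=C/CC1 | intermediate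
23 | (1(10)E,4E,7(11)Z)-9-[(4-methoxybenzyl)oxy]germacra-1(10),4,7(11)-triene-12,15-diol | OC/C1=C/C/C(=C(\C)CO)CC(OCc2ccc(OC)cc2)/C(C)=C/CC1 | intermediate
24 | (7S,11R)-7,11-epoxy-9-[(4-methoxybenzyl)oxy]germacra-1(10),4-diene-12,15-diol (not isolated) | OC/C1=C/C[C@]2(O[C@]2(C)CO)CC(OCc3ccc(OC)cc3)/C(C)=C/CC1 | intermediate
25 | (4R,5R,7R,11R)-4,5:7,11-diepoxy-9-[(4-methoxybenzyl)oxy]germacr-1(10)-ene-12,15-diol (C9 epimers) | OC[C@]12CC/C=C(\C)C(OCc4ccc(OC)cc4)C[C@]3(C[C@H]1O2)O[C@]3(C)CO | intermediate
26 | (4R,5R,7R,11R)-4,5:7,11-diepoxy-9-[(4-methoxybenzyl)oxy]germacr-1(10)-ene-12,15-diyl diacetate (C9 epimers) | CC(=O)OC[C@]12CC/C=C(\C)C(OCc4ccc(OC)cc4)C[C@]3(C[C@H]1O2)O[C@]3(C)COC(C)=O | intermediate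
27 | (4R,5R,7R,11R)-4,5:7,11-diepoxy-9-hydroxygermacr-1(10)-ene-12,15-diyl diacetate (C9 epimers) | CC(=O)OC[C@]12CC/C=C(\C)C(O)C[C@]3(C[C@H]1O2)O[C@]3(C)COC(C)=O | intermediate
28 | (1(10)E,4R,5R,7S,11R)-4,5:7,11-diepoxy-9-oxogermacr-1(10)-ene-12,15-diyl diacetate | CC(=O)OC[C@]12CC/C=C(\C)C(=O)C[C@]3(C[C@H]1O2)O[C@]3(C)COC(C)=O | target

## Step count and least certain steps

Total step count: 20. Longest linear sequence: 20 steps (1 to 28); compounds 4, 6, 9 and 17 enter as purchased.

Step 6 (key step). The process most likely to interfere is enolisation of the C7 ketone instead of the phosphonate. An enolate toward C8 expels the C9 carboxylate and gives a conjugated dienone; an enolate toward C6 expels methoxide from C5. Both become important if addition of the hindered α-methyl carbanion to the dialkyl ketone is slow. The fallback sets out from 8 and replaces the olefination by an aldol-type closure followed by dehydration. Acylation of 8 with 2-bromopropanoyl bromide and pyridine at −20 °C gives the 2-bromopropanoate F1. SmI2 in THF at −78 °C generates the samarium enolate, which adds to the C7 ketone in an intramolecular Reformatsky reaction to give the β-hydroxy lactone F2. Dehydration with thionyl chloride and pyridine removes the acidic C11 proton and the tertiary hydroxyl; any β,γ-isomer is brought into conjugation by brief contact with an amine base. The route is rejoined at 11.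

Step 14. Two processes threaten it. The first is intermolecular olefination (oligomers) competing with an entropically and enthalpically demanding ten-membered closure. The second is base-induced enolisation of aldehyde 20 at C6, which is both α to the formyl group and allylic; this would move the C7=C11 double bond into conjugation and lose the geometry set in step 6, and the same migration can begin under the acid of step 13. The fallback sets out from 16 and closes the ring without added base, by a Wittig reaction of a stabilised ylide. Heating 16 with two equivalents of ethyl (triphenylphosphoranylidene)acetate in ethyl acetate gives the phosphonium iodide F3. The second equivalent deprotonates it to the α-alkylated ylide acetal F4. Hydrolysis of the acetal as in step 13 (the ylide is held as its conjugate acid and released by a bicarbonate wash) gives the ylide aldehyde F5. F5 is diluted at once into toluene at 80 °C (about 1 mM) and cyclises to 21, where the route is rejoined.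

Step 17. Three processes are of concern. First, facial bias imposed by the ten-membered ring may oppose the catalyst for one of the two C9 epimers and give oxirane diastereomers. Second, the tetrasubstituted allylic alcohol may react slowly. Third, the titanium alkoxide may promote opening of the tertiary epoxy alcohols, including transannular attack by C1=C10. The fallback sets out from 23 and removes both the C9 stereocentre and the nucleophilic alkene before the epoxidation. Silylation with chlorotriethylsilane and imidazole gives the bis(triethylsilyl) ether F6. DDQ in buffered CH2Cl2 cleaves the benzyl-type ether to the C9 alcohol F7, and Dess–Martin oxidation gives the dienone F8. Buffered HF·pyridine releases the achiral dienone diol F9. The Sharpless epoxidation of step 17 on this substrate, now without matched or mismatched cases and with C1=C10 deactivated as an enone, gives the bis-epoxy keto diol F10. Acetylation with acetic anhydride and pyridine then gives 28 directly.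

Step 4. Proton transfer to the more acidic C3 methylene of 6 (between carbonyl and acetal), followed by loss of methoxide, can consume the ketone. The lithium aldolate can also revert or dehydrate before the quench. The fallback sets out from 6 and 5 and avoids a strongly basic aldolate. Ketone 6 is converted with LiN(iPr)2 and chlorotrimethylsilane at −78 °C into the silyl enol ether F11, which is freed from its regioisomer by distillation. A Lewis-base-catalysed Mukaiyama aldol addition to 5 (lithium acetate, 10 mol%, DMF, −45 °C) gives the O-silylated aldol F12. Citric acid in methanol at 0 °C removes the trimethylsilyl group, and the route is rejoined at 8.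

## Further compounds

F1 | step 6 | (3E)-1-[(tert-butyldimethylsilyl)oxy]-9,9-dimethoxy-4-methyl-7-oxonon-3-en-5-yl 2-bromopropanoate | CC(Br)C(=O)OC(CC(=O)CC(OC)OC)/C(C)=C/CCO[Si](C)(C)C(C)(C)C
F2 | step 6 | 6-{(2E)-5-[(tert-butyldimethylsilyl)oxy]pent-2-en-2-yl}-4-(2,2-dimethoxyethyl)-4-hydroxy-3-methyltetrahydro-2H-pyran-2-one | CC1C(=O)OC(/C(C)=C/CCO[Si](C)(C)C(C)(C)C)CC1(O)CC(OC)OC
F3 | step 14 | [(5E,9E)-11-[(tert-butyldiphenylsilyl)oxy]-9-(2,2-dimethoxyethyl)-1-ethoxy-7-[(4-methoxybenzyl)oxy]-6,10-dimethyl-1-oxoundeca-5,9-dien-2-yl]triphenylphosphonium iodide | CC(C)(C)[Si](c1ccccc1)(c1ccccc1)OC/C(C)=C(/CC(OC)OC)CC(OCc1ccc(OC)cc1)/C(C)=C/CCC(C(=O)OCC)[P+](c1ccccc1)(c1ccccc1)c1ccccc1.[I-]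
F4 | step 14 | ethyl (5E,9E)-11-[(tert-butyldiphenylsilyl)oxy]-9-(2,2-dimethoxyethyl)-7-[(4-methoxybenzyl)oxy]-6,10-dimethyl-2-(triphenylphosphoranylidene)undeca-5,9-dienoate | CC(C)(C)[Si](c1ccccc1)(c1ccccc1)OC/C(C)=C(/CC(OC)OC)CC(OCc1ccc(OC)cc1)/C(C)=C/CCC(C(=O)OCC)=P(c1ccccc1)(c1ccccc1)c1ccccc1
F5 | step 14 | ethyl (5E,9E)-11-[(tert-butyldiphenylsilyl)oxy]-7-[(4-methoxybenzyl)oxy]-6,10-dimethyl-9-(2-oxoethyl)-2-(triphenylphosphoranylidene)undeca-5,9-dienoate | CC(C)(C)[Si](c1ccccc1)(c1ccccc1)OC/C(C)=C(/CC=O)CC(OCc1ccc(OC)cc1)/C(C)=C/CCC(C(=O)OCC)=P(c1ccccc1)(c1ccccc1)c1ccccc1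
F6 | step 17 | (1(10)E,4E,7(11)Z)-9-[(4-methoxybenzyl)oxy]-12,15-bis[(triethylsilyl)oxy]germacra-1(10),4,7(11)-triene | CC[Si](CC)(CC)OC/C1=C/C/C(=C(\C)CO[Si](CC)(CC)CC)CC(OCc2ccc(OC)cc2)/C(C)=C/CC1
F7 | step 17 | (1(10)E,4E,7(11)Z)-12,15-bis[(triethylsilyl)oxy]germacra-1(10),4,7(11)-trien-9-ol | CC[Si](CC)(CC)OC/C1=C/C/C(=C(\C)CO[Si](CC)(CC)CC)CC(O)/C(C)=C/CC1
F8 | step 17 | (1(10)E,4E,7(11)Z)-12,15-bis[(triethylsilyl)oxy]germacra-1(10),4,7(11)-trien-9-one | CC[Si](CC)(CC)OC/C1=C/C/C(=C(\C)CO[Si](CC)(CC)CC)CC(=O)/C(C)=C/CC1
F9 | step 17 | (1(10)E,4E,7(11)Z)-12,15-dihydroxygermacra-1(10),4,7(11)-trien-9-one | OC/C1=C/C/C(=C(\C)CO)CC(=O)/C(C)=C/CC1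
F10 | step 17 | (1(10)E,4R,5R,7S,11R)-4,5:7,11-diepoxy-12,15-dihydroxygermacr-1(10)-en-9-one | OC[C@]12CC/C=C(\C)C(=O)C[C@]3(C[C@H]1O2)O[C@]3(C)CO
F11 | step 4 | 4,4-dimethoxy-2-[(trimethylsilyl)oxy]but-1-ene | C=C(O[Si](C)(C)C)CC(OC)OC
F12 | step 4 | (E)-9-[(tert-butyldimethylsilyl)oxy]-1,1-dimethoxy-6-methyl-5-[(trimethylsilyl)oxy]non-6-en-3-one | COC(OC)CC(=O)CC(O[Si](C)(C)C)/C(C)=C/CCO[Si](C)(C)C(C)(C)C
A1 | alternative 1 | 4,5:7,11-diepoxy-9-hydroxygermacr-1(10)-ene-12,15-diyl diacetate with the oxirane configurations of the target (either C9 epimer; identical with 27) | CC(=O)OC[C@]12CC/C=C(\C)C(O)C[C@]3(C[C@H]1O2)O[C@]3(C)COC(C)=O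
A2 | alternative 1 | open-chain 9,10-seco iodo aldehyde: C10 (E)-alkenyl iodide and C9 aldehyde, with both oxiranes and both acetates of the target | CC(=O)OC[C@@]1(CC/C=C(\C)I)O[C@@H]1C[C@@]2(CC=O)O[C@]2(C)COC(C)=O
A3 | alternative 2 | 3-methyl-4-(1,3-dioxolan-2-ylmethyl)furan-2(5H)-one | CC1=C(CC2OCCO2)COC1=O
A4 | alternative 2 | but-2-yn-1-ol | CC#CCO
A5 | alternative 2 | (1,3-dioxolan-2-ylmethyl)magnesium bromide | Br[Mg]CC1OCCO1
A6 | alternative 3 | ten-membered triene with phenylsulfonyl on C2 and tert-butyldimethylsilyl ethers on the C9, C12 and C15 oxygens | O=S(=O)(c1ccccc1)C2C/C(CO[Si](C)(C)C(C)(C)C)=C\C/C(=C(\C)CO[Si](C)(C)C(C)(C)C)CC(O[Si](C)(C)C(C)(C)C)/C(C)=C/2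
A7 | alternative 3 | open-chain 2,3-seco precursor: C2 allylic phenyl sulfone and C3 allylic chloride, with tert-butyldimethylsilyl ethers on the C9, C12 and C15 oxygens | O=S(=O)(c1ccccc1)C/C=C(\C)C(O[Si](C)(C)C(C)(C)C)C/C(=C(/C)CO[Si](C)(C)C(C)(C)C)C/C=C(\CCl)CO[Si](C)(C)C(C)(C)C
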